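**Retrosynthetic overview**
1. Target 24 ⇒ removal of two TBS ethers from 23; 23 ⇒ Yamaguchi ester bond between bicyclic allylic alcohol 14 and dienoic acid 22.
2. 14 ⇒ stereoretentive C–B oxidation of allylic boronate 13.
3. 13 ⇒ one-pot alkynyl–allyl coupling (9 + 10), propargyl→allenyl shift and intramolecular Diels–Alder reaction of a vinylallenyl ketone. Ring A and ring B close together in this operation, the only ring-forming event; alkene geometry sets C3/C4/C5 and the C7 silyloxy centre sets the absolute sense.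
4. Ynone 9 ⇒ methyl (R)-glycidate + (E)-2-bromobut-2-ene (copper-catalysed epoxide opening), silylation, Weinreb amide, ethynyl Grignard.
5. Acid 22 ⇒ Brown (Z)-crotylboration of acetaldehyde, silylation, cross-metathesis with penta-2,4-dienoic acid.

Numbering used in the text (eremophilane-type): C3 = ester-bearing CH, C4 = CHMe, C5 = quaternary C–Me, C6 = CH2, C7 = CHOH, C8 = C=O, C9=C10 and C1=C2; ring A = C1–C5 + C10, ring B = C5–C10.
Assumption: carbon building blocks are numbered as compounds; auxiliary reagents (silyl chlorides, bases, catalysts) appear only on the Conditions and Reagents lines.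

**Route**

Step 1
Reactants: 1 (E)-2-bromobut-2-ene; 2 methyl (2R)-oxirane-2-carboxylate (methyl (R)-glycidate)
Product: 5 methyl (2R,4E)-2-hydroxy-4-methylhex-4-enoate, via (Z)-but-2-en-2-yllithium 3 (not isolated), via (E)-but-2-en-2-ylmagnesium bromide 4 (not isolated)
Conditions: t-BuLi (2 equiv), Et2O, −78 °C; MgBr2·OEt2; CuI (10 mol%), then 2, THF, −78 → −30 °C; aqueous work-up
Reagents that add atoms: none
Why: Br–Li exchange with t-BuLi keeps the alkene geometry (the two methyls stay cis), and the derived Grignard reagent under CuI catalysis opens the glycidate at the unsubstituted CH2 (copper-catalysed epoxide opening), so the (R) carbinol of 2 is carried over untouched as the future C7 stereocenter.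

Step 2
Reactants: 5 methyl (2R,4E)-2-hydroxy-4-methylhex-4-enoate
Product: 6 methyl (2R,4E)-2-[(tert-butyldimethylsilyl)oxy]-4-methylhex-4-enoate
Conditions: TBSCl, imidazole, DMF, rt
Reagents that add atoms: tert-butyldimethylsilyl chloride, CC(C)(C)[Si](C)(C)Cl
Why: Standard silylation of a secondary alcohol, giving a bulky α-silyloxy group that later resists enolisation and directs the cycloaddition; no stereocenter is touched.

Step 3
Reactants: 6 methyl (2R,4E)-2-[(tert-butyldimethylsilyl)oxy]-4-methylhex-4-enoate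
Product: 7 (2R,4E)-2-[(tert-butyldimethylsilyl)oxy]-N-methoxy-N,4-dimethylhex-4-enamide
Conditions: MeNH(OMe)·HCl, i-PrMgCl (3 equiv), THF, −20 → 0 °C
Reagents that add atoms: N,O-dimethylhydroxylamine hydrochloride, CNOC.Cl
Why: Direct ester-to-Weinreb-amide aminolysis with the magnesium amide proceeds without epimerising the α-silyloxy center.

Step 4
Reactants: 7 (2R,4E)-2-[(tert-butyldimethylsilyl)oxy]-N-methoxy-N,4-dimethylhex-4-enamide; 8 ethynylmagnesium bromide
Product: 9 (4R,6E)-4-[(tert-butyldimethylsilyl)oxy]-6-methyloct-6-en-1-yn-3-one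
Conditions: THF, 0 °C; inverse quench into cold 1 M HCl
Reagents that add atoms: none
Why: Weinreb ketone synthesis stops at the ynone through the chelated tetrahedral intermediate, and the acidic inverse quench keeps the liberated amine from adding to the terminal ynone.

Step 5
Reactants: 9 (4R,6E)-4-[(tert-butyldimethylsilyl)oxy]-6-methyloct-6-en-1-yn-3-one; 10 (E)-2-(3-chloroprop-1-en-1-yl)-4,4,5,5-tetramethyl-1,3,2-dioxaborolane
Product: 13 (3R,4aR,5S,6S)-3-[(tert-butyldimethylsilyl)oxy]-4a,5-dimethyl-6-(4,4,5,5-tetramethyl-1,3,2-dioxaborolan-2-yl)-4,4a,5,6-tetrahydronaphthalen-2(3H)-one, via skipped enyne ketone 11 (not isolated), via vinylallenyl ketone 12 (not isolated)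
Conditions: CuI (20 mol%), NaI (20 mol%), K2CO3 (1.5 equiv), DMF, 0 °C → rt, Ar; then dilute with toluene (0.01 M), Et3N (1 equiv), BHT, 60 °C
Reagents that add atoms: none
Why: Proposed new method: the copper acetylide of 9 is allylated by 10 (closest known type: copper-catalysed coupling of terminal alkynes with allyl halides) to give 11, whose CH2 between the ynone and the vinylboronate is acidic enough for carbonate/amine to shift it to allenyl ketone 12 (known base-mediated propargyl-to-allenyl isomerisation of ynones), and 12 closes rings A and B by an intramolecular Diels–Alder reaction of a vinylallene (known for allene-terminus tethers and unactivated alkenes) in which the allene geometry forces the tether exo, so both dienophile methyls sit endo and end up cis to the outside (E) boryl group (all-cis C3/C4/C5), while the base-equilibrated allene axis lets the C7 OTBS group select the half-chair transition state in which it is pseudo-equatorial and anti to the C5 methyl, which fixes the absolute sense.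

Step 6
Reactants: 13 (3R,4aR,5S,6S)-3-[(tert-butyldimethylsilyl)oxy]-4a,5-dimethyl-6-(4,4,5,5-tetramethyl-1,3,2-dioxaborolan-2-yl)-4,4a,5,6-tetrahydronaphthalen-2(3H)-one
Product: 14 (3R,4aR,5R,6S)-3-[(tert-butyldimethylsilyl)oxy]-6-hydroxy-4a,5-dimethyl-4,4a,5,6-tetrahydronaphthalen-2(3H)-one
Conditions: NaBO3·4H2O, THF/H2O (1:1), 0 °C → rt
Reagents that add atoms: sodium perborate tetrahydrate NaBO3·4H2O, [Na+].[O-]OB=O.O.O.O.O
Why: Perborate oxidation of the allylic pinacol boronate proceeds by 1,2-migration with retention and without allylic shift (stereoretentive C–B oxidation), so the C3 hydroxyl arrives cis to both methyls.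

Step 7
Reactants: 15 (Z)-but-2-ene; 16 acetaldehyde
Product: 19 (2S,3S)-3-methylpent-4-en-2-ol, via (Z)-crotylpotassium 17 (not isolated), via (Z)-crotyldiisopinocampheylborane 18 (not isolated)
Conditions: KOt-Bu, n-BuLi, THF, −78 → −45 °C; (+)-Ipc2BOMe [from (−)-α-pinene], −78 °C; BF3·OEt2; then 16, −78 °C; NaOH, H2O2
Reagents that add atoms: none
Why: Brown asymmetric crotylboration, in which the (Z)-crotyl group gives the syn diastereomer through a chair Zimmerman–Traxler transition state and the isopinocampheyl groups derived from (−)-α-pinene direct attack to the Re face of acetaldehyde, giving the (2S,3S) alcohol.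

Step 8
Reactants: 19 (2S,3S)-3-methylpent-4-en-2-ol
Product: 20 tert-butyldimethyl{[(2S,3S)-3-methylpent-4-en-2-yl]oxy}silane
Conditions: TBSCl, imidazole, DMF, rt
Reagents that add atoms: tert-butyldimethylsilyl chloride, CC(C)(C)[Si](C)(C)Cl
Why: Standard silylation protects the side-chain hydroxyl for the later esterification and does not touch either stereocenter.

Step 9
Reactants: 20 tert-butyldimethyl{[(2S,3S)-3-methylpent-4-en-2-yl]oxy}silane; 21 (2E)-penta-2,4-dienoic acid
Product: 22 (2E,4E,6S,7S)-7-[(tert-butyldimethylsilyl)oxy]-6-methylocta-2,4-dienoic acid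
Conditions: Hoveyda–Grubbs second-generation catalyst [RuCl2(H2IMes)(=CH-C6H4-2-O-i-Pr)] (5 mol%), 21 (3 equiv), 1,4-benzoquinone (10 mol%), CH2Cl2, 40 °C
Reagents that add atoms: none
Why: Olefin cross-metathesis takes place chemoselectively at the terminal vinyl group of the electron-poor diene and gives the new C4=C5 bond E under thermodynamic control, while the existing (2E) bond and the allylic stereocenter are untouched.

Step 10
Reactants: 14 (3R,4aR,5R,6S)-3-[(tert-butyldimethylsilyl)oxy]-6-hydroxy-4a,5-dimethyl-4,4a,5,6-tetrahydronaphthalen-2(3H)-one; 22 (2E,4E,6S,7S)-7-[(tert-butyldimethylsilyl)oxy]-6-methylocta-2,4-dienoic acid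
Product: 23 (1R,2S,7R,8aR)-7-[(tert-butyldimethylsilyl)oxy]-1,8a-dimethyl-6-oxo-1,2,6,7,8,8a-hexahydronaphthalen-2-yl (2E,4E,6S,7S)-7-[(tert-butyldimethylsilyl)oxy]-6-methylocta-2,4-dienoate
Conditions: 22, 2,4,6-trichlorobenzoyl chloride, Et3N, THF, rt; then 14, DMAP, toluene, rt
Reagents that add atoms: none
Why: Yamaguchi esterification through the mixed trichlorobenzoic anhydride and the acyl-DMAP species acylates the hindered secondary allylic alcohol with retention at C3, since the C–O bond of the alcohol is not broken.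

Step 11
Reactants: 23 (1R,2S,7R,8aR)-7-[(tert-butyldimethylsilyl)oxy]-1,8a-dimethyl-6-oxo-1,2,6,7,8,8a-hexahydronaphthalen-2-yl (2E,4E,6S,7S)-7-[(tert-butyldimethylsilyl)oxy]-6-methylocta-2,4-dienoate
Product: 24 (1R,2S,7R,8aR)-7-hydroxy-1,8a-dimethyl-6-oxo-1,2,6,7,8,8a-hexahydronaphthalen-2-yl (2E,4E,6S,7S)-7-hydroxy-6-methylocta-2,4-dienoate (CNP0329432.2)
Conditions: HF·pyridine, pyridine, THF, 0 °C → rt
Reagents that add atoms: none
Why: Buffered fluoride desilylation cleaves both secondary TBS ethers while leaving the dienoate ester, the dienone and the equatorial α-hydroxy ketone (the thermodynamically preferred C7 epimer) intact.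

**Compound list**
1 | (E)-2-bromobut-2-ene | C/C=C(\C)Br | starting material
2 | methyl (2R)-oxirane-2-carboxylate | COC(=O)[C@H]1CO1 | starting material
3 | (Z)-but-2-en-2-yllithium | C/C=C(\C)[Li] | intermediate (not isolated)
4 | (E)-but-2-en-2-ylmagnesium bromide | C/C=C(\C)[Mg]Br | intermediate (not isolated)
5 | methyl (2R,4E)-2-hydroxy-4-methylhex-4-enoate | COC(=O)[C@H](O)C/C(C)=C/C | intermediate
6 | methyl (2R,4E)-2-[(tert-butyldimethylsilyl)oxy]-4-methylhex-4-enoate | COC(=O)[C@H](O[Si](C)(C)C(C)(C)C)C/C(C)=C/C | intermediate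
7 | (2R,4E)-2-[(tert-butyldimethylsilyl)oxy]-N-methoxy-N,4-dimethylhex-4-enamide | CON(C)C(=O)[C@H](O[Si](C)(C)C(C)(C)C)C/C(C)=C/C | intermediate
8 | ethynylmagnesium bromide | C#C[Mg]Br | starting material
9 | (4R,6E)-4-[(tert-butyldimethylsilyl)oxy]-6-methyloct-6-en-1-yn-3-one | C#CC(=O)[C@H](O[Si](C)(C)C(C)(C)C)C/C(C)=C/C | intermediate
10 | (E)-2-(3-chloroprop-1-en-1-yl)-4,4,5,5-tetramethyl-1,3,2-dioxaborolane | ClC/C=C/B1OC(C)(C)C(C)(C)O1 | starting material
11 | (1E,7R,9E)-7-[(tert-butyldimethylsilyl)oxy]-9-methyl-1-(4,4,5,5-tetramethyl-1,3,2-dioxaborolan-2-yl)undeca-1,9-dien-4-yn-6-one | CC1(C)OB(/C=C/CC#CC(=O)[C@H](O[Si](C)(C)C(C)(C)C)C/C(C)=C/C)OC1(C)C | intermediate (not isolated)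
12 | (1E,7R,9E)-7-[(tert-butyldimethylsilyl)oxy]-9-methyl-1-(4,4,5,5-tetramethyl-1,3,2-dioxaborolan-2-yl)undeca-1,3,4,9-tetraen-6-one (both allene-axis epimers, interconverting) | CC1(C)OB(/C=C/C=C=CC(=O)[C@H](O[Si](C)(C)C(C)(C)C)C/C(C)=C/C)OC1(C)C | intermediate (not isolated)
13 | (3R,4aR,5S,6S)-3-[(tert-butyldimethylsilyl)oxy]-4a,5-dimethyl-6-(4,4,5,5-tetramethyl-1,3,2-dioxaborolan-2-yl)-4,4a,5,6-tetrahydronaphthalen-2(3H)-one | CC1(C)OB(OC1(C)C)[C@H]2C=CC3=CC(=O)[C@H](O[Si](C)(C)C(C)(C)C)C[C@]3(C)[C@H]2C | intermediate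
14 | (3R,4aR,5R,6S)-3-[(tert-butyldimethylsilyl)oxy]-6-hydroxy-4a,5-dimethyl-4,4a,5,6-tetrahydronaphthalen-2(3H)-one | O[C@H]1C=CC2=CC(=O)[C@H](O[Si](C)(C)C(C)(C)C)C[C@]2(C)[C@H]1C | intermediate
15 | (Z)-but-2-ene | C/C=C\C | starting material
16 | acetaldehyde | CC=O | starting material
17 | (2Z)-but-2-en-1-ylpotassium | C/C=C\C[K] | intermediate (not isolated)
18 | [(2Z)-but-2-en-1-yl]bis[(1S,2R,3S,5S)-2,6,6-trimethylbicyclo[3.1.1]heptan-3-yl]borane | C/C=C\CB([C@H]1C[C@H]2C[C@@H]([C@@H]1C)C2(C)C)[C@H]1C[C@H]2C[C@@H]([C@@H]1C)C2(C)C | intermediate (not isolated)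
19 | (2S,3S)-3-methylpent-4-en-2-ol | C[C@H](O)[C@@H](C)C=C | intermediate
20 | tert-butyldimethyl{[(2S,3S)-3-methylpent-4-en-2-yl]oxy}silane | C[C@H](O[Si](C)(C)C(C)(C)C)[C@@H](C)C=C | intermediate
21 | (2E)-penta-2,4-dienoic acid | C=C/C=C/C(=O)O | starting material
22 | (2E,4E,6S,7S)-7-[(tert-butyldimethylsilyl)oxy]-6-methylocta-2,4-dienoic acid | C[C@H](O[Si](C)(C)C(C)(C)C)[C@@H](C)/C=C/C=C/C(=O)O | intermediate
23 | (1R,2S,7R,8aR)-7-[(tert-butyldimethylsilyl)oxy]-1,8a-dimethyl-6-oxo-1,2,6,7,8,8a-hexahydronaphthalen-2-yl (2E,4E,6S,7S)-7-[(tert-butyldimethylsilyl)oxy]-6-methylocta-2,4-dienoate | C[C@H](O[Si](C)(C)C(C)(C)C)[C@@H](C)/C=C/C=C/C(=O)O[C@H]1C=CC2=CC(=O)[C@H](O[Si](C)(C)C(C)(C)C)C[C@]2(C)[C@H]1C | intermediate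
24 | (1R,2S,7R,8aR)-7-hydroxy-1,8a-dimethyl-6-oxo-1,2,6,7,8,8a-hexahydronaphthalen-2-yl (2E,4E,6S,7S)-7-hydroxy-6-methylocta-2,4-dienoate | C[C@H](O)[C@@H](C)/C=C/C=C/C(=O)O[C@H]1C=CC2=CC(=O)[C@H](O)C[C@]2(C)[C@H]1C | target

**Step count and risks**
Total steps: 11. Longest linear sequence: 8 (steps 1–6, 10, 11).

The three steps most likely to fail:

Step 5 (coupling, isomerisation and cycloaddition in one pot). Possible failures are a sluggish copper coupling on the electron-poor ynone, protonation of the extended anion at the wrong carbon, partial epimerisation at C7 before the cycloaddition, or a low facial ratio from the C7 silyloxy group. The fallback sets out from 7 and comes back at 14, and replaces the boron-substituted diene by an oxygen-substituted one built by plain acetylide acylation. Commercial (2E)-pent-2-en-4-yn-1-ol F1 is silylated (TESCl, imidazole) to triethyl{[(2E)-pent-2-en-4-yn-1-yl]oxy}silane F2. Deprotonation with n-BuLi at −78 °C gives lithium acetylide F3, which adds to 7 to give the conjugated enynone F4. A hindered guanidine base (2-tert-butyl-1,1,3,3-tetramethylguanidine, toluene, 60–80 °C) moves a proton from the CH2–OTES carbon to the ketone α-carbon, giving the silyloxy-vinylallenyl ketone F5. Only its (E)-enol ether isomer can reach the Diels–Alder transition state, while the (Z) isomer re-equilibrates through the enynone. The same vinylallene cycloaddition gives the C3 triethylsilyl ether F6, and PPTS in MeOH removes the TES group selectively to give 14 without any boron oxidation.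

Step 9 (cross-metathesis with the free dienoic acid). The risks are metathesis at the conjugated C2=C3 bond, polymerisation of 21, or slow turnover with the branched allylic partner. The fallback sets out from 20 and comes back at 22, and builds the diene by olefination. Ozonolysis of 20 (O3, CH2Cl2, −78 °C; PPh3) gives (2R,3S)-3-[(tert-butyldimethylsilyl)oxy]-2-methylbutanal F7. Vinylogous Horner–Wadsworth–Emmons reaction with triethyl (2E)-4-phosphonobut-2-enoate F8 (LiHMDS, THF, −78 → 0 °C) gives ethyl (2E,4E,6S,7S)-7-[(tert-butyldimethylsilyl)oxy]-6-methylocta-2,4-dienoate F9, and LiOH in THF/MeOH/H2O gives 22.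

Step 10 (acylation of the hindered C3 alcohol, which is flanked by the cis C4 methyl). The fallback sets out from 14 and 20 and comes back at 23, and builds the dienoate on the core. Alcohol 14 is acylated with the small, highly reactive 2-(diethoxyphosphoryl)acetic acid F10 (DCC, CH2Cl2) to give (1R,2S,7R,8aR)-7-[(tert-butyldimethylsilyl)oxy]-1,8a-dimethyl-6-oxo-1,2,6,7,8,8a-hexahydronaphthalen-2-yl 2-(diethoxyphosphoryl)acetate F11. In parallel, cross-metathesis of 20 with (2E)-but-2-enal F12 (Hoveyda–Grubbs second-generation catalyst, CH2Cl2, 40 °C) gives (2E,4S,5S)-5-[(tert-butyldimethylsilyl)oxy]-4-methylhex-2-enal F13. A Masamune–Roush Horner–Wadsworth–Emmons reaction of F11 with F13 (LiCl, DBU, MeCN) forms the (2E) bond and gives 23.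

**Further compounds**
F1 | step 5 | (2E)-pent-2-en-4-yn-1-ol | OC/C=C/C#C
F2 | step 5 | triethyl{[(2E)-pent-2-en-4-yn-1-yl]oxy}silane | CC[Si](CC)(CC)OC/C=C/C#C
F3 | step 5 | lithium acetylide of F2, [(3E)-5-[(triethylsilyl)oxy]pent-3-en-1-yn-1-yl]lithium | CC[Si](CC)(CC)OC/C=C/C#C[Li]
F4 | step 5 | (2E,7R,9E)-7-[(tert-butyldimethylsilyl)oxy]-9-methyl-1-[(triethylsilyl)oxy]undeca-2,9-dien-4-yn-6-one | CC[Si](CC)(CC)OC/C=C/C#CC(=O)[C@H](O[Si](C)(C)C(C)(C)C)C/C(C)=C/C
F5 | step 5 | (1E,7R,9E)-7-[(tert-butyldimethylsilyl)oxy]-9-methyl-1-[(triethylsilyl)oxy]undeca-1,3,4,9-tetraen-6-one | CC[Si](CC)(CC)O/C=C/C=C=CC(=O)[C@H](O[Si](C)(C)C(C)(C)C)C/C(C)=C/C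
F6 | step 5 | (3R,4aR,5R,6S)-3-[(tert-butyldimethylsilyl)oxy]-4a,5-dimethyl-6-[(triethylsilyl)oxy]-4,4a,5,6-tetrahydronaphthalen-2(3H)-one | CC[Si](CC)(CC)O[C@H]1C=CC2=CC(=O)[C@H](O[Si](C)(C)C(C)(C)C)C[C@]2(C)[C@H]1C
F7 | step 9 | (2R,3S)-3-[(tert-butyldimethylsilyl)oxy]-2-methylbutanal | C[C@H](O[Si](C)(C)C(C)(C)C)[C@@H](C)C=O
F8 | step 9 | triethyl (2E)-4-phosphonobut-2-enoate | CCOC(=O)/C=C/CP(=O)(OCC)OCC
F9 | step 9 | ethyl (2E,4E,6S,7S)-7-[(tert-butyldimethylsilyl)oxy]-6-methylocta-2,4-dienoate | C[C@H](O[Si](C)(C)C(C)(C)C)[C@@H](C)/C=C/C=C/C(=O)OCC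
F10 | step 10 | 2-(diethoxyphosphoryl)acetic acid | CCOP(=O)(CC(=O)O)OCC
F11 | step 10 | (1R,2S,7R,8aR)-7-[(tert-butyldimethylsilyl)oxy]-1,8a-dimethyl-6-oxo-1,2,6,7,8,8a-hexahydronaphthalen-2-yl 2-(diethoxyphosphoryl)acetate | CCOP(=O)(CC(=O)O[C@H]1C=CC2=CC(=O)[C@H](O[Si](C)(C)C(C)(C)C)C[C@]2(C)[C@H]1C)OCC
F12 | step 10 | (2E)-but-2-enal | C/C=C/C=O
F13 | step 10 | (2E,4S,5S)-5-[(tert-butyldimethylsilyl)oxy]-4-methylhex-2-enal | C[C@H](O[Si](C)(C)C(C)(C)C)[C@@H](C)/C=C/C=O
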